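**Retrosynthetic overview**

1. Target 24 comes from 23 by removal of two MOM groups, and 23 from the 5-fluoroflavone 21 by exchange of the C5 fluoride for hydroxyl.
2. Ring C is closed last, at O1–C8a: 21 comes from the 2-(MOM-oxy)-1,3-diketone 19 by attack of its enolate oxygen on an ortho C–F of ring A. Rings A and B are carried intact from aromatic starting materials.
3. 19 comes from aldol addition of the ring B α-(MOM-oxy)ketone 16 to the ring A aldehyde 11, then oxidation.
4. 11 comes from 3,5-difluoroanisole (silyl block between the fluorines, two ortho-lithiation/prenylations, desilylation, formylation). 16 comes from 3'-hydroxy-4'-methoxyacetophenone.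
5. Feature used: O1 (on C8a) and the 5-OH (on C5) sit on the two equivalent ring A carbons that flank the acyl-bearing C4a and lie meta to the C7 methoxy. Two identical C–F bonds there supply one leaving group for ring closure and one masked hydroxyl.

Key step: step 11

Remark: the target has no stereocentre and both prenyl alkenes carry geminal methyl groups, so no configuration needs control. The two stereocentres of aldol 18 are transient.

**Route**

Step 1
Reactants: 1 3,5-difluoroanisole
Product: 3 (2,6-difluoro-4-methoxyphenyl)triethylsilane, via aryllithium 2 (not isolated)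
Conditions: n-BuLi, THF, −78 °C; Et3SiCl, −78 °C → rt
Reagents that add atoms: chlorotriethylsilane, CC[Si](Cl)(CC)CC
Why: The proton between the two fluorines is the most acidic on the ring, so directed ortho-lithiation occurs there and silylation blocks that position for the next two steps.

Step 2
Reactants: 3 (2,6-difluoro-4-methoxyphenyl)triethylsilane; 4 prenyl bromide
Product: 6 [2,6-difluoro-4-methoxy-3-(3-methylbut-2-enyl)phenyl]triethylsilane, via aryllithium 5 (not isolated)
Conditions: s-BuLi, THF, −78 °C; CuBr·SMe2 (10 mol%), 4, −78 → −40 °C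
Reagents that add atoms: none
Why: With the most acidic site blocked, directed ortho-lithiation should take the proton flanked by OMe and F, and copper-catalysed allylic substitution at the primary carbon of prenyl bromide should give the linear prenyl arene; the low temperature prevents LiF loss to an aryne.

Step 3
Reactants: 6 [2,6-difluoro-4-methoxy-3-(3-methylbut-2-enyl)phenyl]triethylsilane; 4 prenyl bromide
Product: 8 [2,6-difluoro-4-methoxy-3,5-bis(3-methylbut-2-enyl)phenyl]triethylsilane, via aryllithium 7 (not isolated)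
Conditions: s-BuLi, THF, −78 °C; CuBr·SMe2 (10 mol%), 4, −78 → −40 °C
Reagents that add atoms: none
Why: The last ring proton is again flanked by OMe and F, so directed ortho-lithiation at −78 °C should be kinetically faster than lateral deprotonation of the prenyl CH2, and the same copper-catalysed allylation follows.

Step 4
Reactants: 8 [2,6-difluoro-4-methoxy-3,5-bis(3-methylbut-2-enyl)phenyl]triethylsilane
Product: 9 1,5-difluoro-3-methoxy-2,4-bis(3-methylbut-2-enyl)benzene
Conditions: Bu4NF·3H2O, THF, rt
Reagents that add atoms: none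
Why: Fluoride attack at silicon releases an aryl anion stabilised by two ortho fluorines, which water protonates (protodesilylation).

Step 5
Reactants: 9 1,5-difluoro-3-methoxy-2,4-bis(3-methylbut-2-enyl)benzene
Product: 11 2,6-difluoro-4-methoxy-3,5-bis(3-methylbut-2-enyl)benzaldehyde, via aryllithium 10 (not isolated)
Conditions: n-BuLi, THF, −78 °C; DMF, −78 → 0 °C; H2O
Reagents that add atoms: N,N-dimethylformamide, CN(C)C=O
Why: The freed proton between the two fluorines is far more acidic than the benzylic/allylic CH2 groups, so ortho-lithiation and formylation with DMF should give the aldehyde cleanly.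

Step 6
Reactants: 12 3'-hydroxy-4'-methoxyacetophenone
Product: 13 2-bromo-1-(3-hydroxy-4-methoxyphenyl)ethanone
Conditions: CuBr2 (2.1 equiv), EtOAc/CHCl3 1:1, reflux
Reagents that add atoms: copper dibromide, Br[Cu]Br
Why: CuBr2 brominates the enolisable methyl ketone at the α-carbon and is known to leave free phenolic rings unbrominated.

Step 7
Reactants: 13 2-bromo-1-(3-hydroxy-4-methoxyphenyl)ethanone
Product: 15 2-hydroxy-1-(3-hydroxy-4-methoxyphenyl)ethanone, via formate ester 14 (not isolated)
Conditions: HCO2Na, EtOH/H2O, reflux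
Reagents that add atoms: sodium formate, [Na+].[O-]C=O
Why: SN2 displacement of the phenacyl bromide by formate and solvolysis of the labile formate ester give the α-hydroxy ketone, and the weakly basic medium leaves the phenol un-ionised.

Step 8
Reactants: 15 2-hydroxy-1-(3-hydroxy-4-methoxyphenyl)ethanone
Product: 16 2-(methoxymethoxy)-1-[4-methoxy-3-(methoxymethoxy)phenyl]ethanone
Conditions: MeOCH2Cl (3 equiv), i-Pr2NEt, CH2Cl2, 0 °C → rt
Reagents that add atoms: chloromethyl methyl ether, COCCl
Why: O-alkylation with MOMCl and Hünig's base protects the phenol and the primary alcohol in one operation.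

Step 9
Reactants: 16 2-(methoxymethoxy)-1-[4-methoxy-3-(methoxymethoxy)phenyl]ethanone; 11 2,6-difluoro-4-methoxy-3,5-bis(3-methylbut-2-enyl)benzaldehyde
Product: 18 3-[2,6-difluoro-4-methoxy-3,5-bis(3-methylbut-2-enyl)phenyl]-3-hydroxy-2-(methoxymethoxy)-1-[4-methoxy-3-(methoxymethoxy)phenyl]propan-1-one (racemic mixture of diastereomers), via lithium enolate 17 (not isolated)
Conditions: LiN(SiMe3)2, THF, −78 °C; 11, −78 °C; AcOH quench at −78 °C
Reagents that add atoms: none
Why: Aldol addition of the chelated lithium enolate to the electron-poor, non-enolisable aldehyde is fast at −78 °C; the two new stereocentres are formed without control because step 10 removes one and step 11 the other.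

Step 10
Reactants: 18 aldol adduct
Product: 19 1-[2,6-difluoro-4-methoxy-3,5-bis(3-methylbut-2-enyl)phenyl]-2-(methoxymethoxy)-3-[4-methoxy-3-(methoxymethoxy)phenyl]propane-1,3-dione (racemic, enolisable)
Conditions: 2-iodoxybenzoic acid (IBX), EtOAc, 75 °C
Reagents that add atoms: none
Why: IBX oxidation of β-hydroxy ketones gives 1,3-diketones without over-oxidation of the central carbon and leaves the prenyl alkenes and MOM ethers untouched.

Step 11
Reactants: 19 2-(methoxymethoxy)-1,3-diketone
Product: 21 5-fluoro-7-methoxy-3-(methoxymethoxy)-2-[4-methoxy-3-(methoxymethoxy)phenyl]-6,8-bis(3-methylbut-2-enyl)chromen-4-one, via cesium enolate 20 (not isolated)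
Conditions: Cs2CO3, DMF, 70 °C
Reagents that add atoms: none
Why: Cs2CO3 deprotonates the central carbon of 19 to the delocalised enolate 20, whose oxygen on the ring B side adds to a fluorine-bearing carbon ortho to the ring A acyl group; the Meisenheimer complex is stabilised by that acyl group and by the second fluorine, and loss of fluoride forms the O1–C8a bond. The closest known reaction is the base-mediated cyclisation of 1-(2-fluoroaryl)-1,3-diketones to chromones and flavones by intramolecular nucleophilic aromatic substitution. Ring C closes as a six-membered ring by addition–elimination at an sp2 aromatic carbon (formally 6-endo-trig, with C8a=C4a as the accepting bond). No stereocentre is formed, and the one at C2 of 19 becomes sp2. The step needs O- over C-attack and one defined C–F: only the ring B-side oxygen can reach a C–F bond through a six-membered transition state (the other oxygen or the central carbon would close a four-membered ring), and the two fluorines are equivalent by the symmetry of ring A. The C7 methoxy is meta to the reacting carbon, so it does not deactivate it by resonance.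

Step 12
Reactants: 21 5-fluoroflavone
Product: 23 5-hydroxy-7-methoxy-3-(methoxymethoxy)-2-[4-methoxy-3-(methoxymethoxy)phenyl]-6,8-bis(3-methylbut-2-enyl)chromen-4-one, via sulfonylethyl ether 22 (not isolated)
Conditions: MeSO2CH2CH2OH (1.5 equiv), NaH (3 equiv), DMF, 0 → 40 °C; AcOH quench
Reagents that add atoms: 2-(methylsulfonyl)ethanol, CS(=O)(=O)CCO
Why: The C5 fluoride is ortho to the C4 carbonyl and should undergo nucleophilic aromatic substitution by the alkoxide, after which E1cB loss of methyl vinyl sulfone from ether 22 releases the phenoxide (hydroxide-surrogate method for activated aryl fluorides).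

Step 13
Reactants: 23 5-hydroxy bis-MOM flavone
Product: 24 3,5-dihydroxy-2-(3-hydroxy-4-methoxyphenyl)-7-methoxy-6,8-bis(3-methylbut-2-enyl)chromen-4-one (target)
Conditions: 2 M aq. HCl, MeOH/THF, 45 °C
Reagents that add atoms: none
Why: Acid-catalysed acetal exchange in methanol removes both MOM groups; dilute acid and mild temperature should spare the prenyl alkenes, and the 5-OH is hydrogen-bonded to C4=O and so poorly nucleophilic towards chroman formation.

**Compound list**

1 | 3,5-difluoroanisole | COc1cc(F)cc(F)c1 | starting material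
2 | (2,6-difluoro-4-methoxyphenyl)lithium | COc1cc(F)c([Li])c(F)c1 | intermediate
3 | (2,6-difluoro-4-methoxyphenyl)triethylsilane | CC[Si](CC)(CC)c1c(F)cc(OC)cc1F | intermediate
4 | prenyl bromide (1-bromo-3-methylbut-2-ene) | CC(C)=CCBr | starting material
5 | [2,4-difluoro-6-methoxy-3-(triethylsilyl)phenyl]lithium | CC[Si](CC)(CC)c1c(F)cc(OC)c([Li])c1F | intermediate
6 | [2,6-difluoro-4-methoxy-3-(3-methylbut-2-enyl)phenyl]triethylsilane | CC[Si](CC)(CC)c1c(F)cc(OC)c(CC=C(C)C)c1F | intermediate
7 | [2,4-difluoro-6-methoxy-5-(3-methylbut-2-enyl)-3-(triethylsilyl)phenyl]lithium | CC[Si](CC)(CC)c1c(F)c([Li])c(OC)c(CC=C(C)C)c1F | intermediate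
8 | [2,6-difluoro-4-methoxy-3,5-bis(3-methylbut-2-enyl)phenyl]triethylsilane | CC[Si](CC)(CC)c1c(F)c(CC=C(C)C)c(OC)c(CC=C(C)C)c1F | intermediate
9 | 1,5-difluoro-3-methoxy-2,4-bis(3-methylbut-2-enyl)benzene | COc1c(CC=C(C)C)c(F)cc(F)c1CC=C(C)C | intermediate
10 | [2,6-difluoro-4-methoxy-3,5-bis(3-methylbut-2-enyl)phenyl]lithium | COc1c(CC=C(C)C)c(F)c([Li])c(F)c1CC=C(C)C | intermediate
11 | 2,6-difluoro-4-methoxy-3,5-bis(3-methylbut-2-enyl)benzaldehyde | COc1c(CC=C(C)C)c(F)c(C=O)c(F)c1CC=C(C)C | intermediate
12 | 3'-hydroxy-4'-methoxyacetophenone | CC(=O)c1ccc(OC)c(O)c1 | starting material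
13 | 2-bromo-1-(3-hydroxy-4-methoxyphenyl)ethanone | COc1ccc(C(=O)CBr)cc1O | intermediate
14 | 2-(3-hydroxy-4-methoxyphenyl)-2-oxoethyl formate | COc1ccc(C(=O)COC=O)cc1O | intermediate
15 | 2-hydroxy-1-(3-hydroxy-4-methoxyphenyl)ethanone | COc1ccc(C(=O)CO)cc1O | intermediate
16 | 2-(methoxymethoxy)-1-[4-methoxy-3-(methoxymethoxy)phenyl]ethanone | COCOCC(=O)c1ccc(OC)c(OCOC)c1 | intermediate
17 | lithium (Z)-2-(methoxymethoxy)-1-[4-methoxy-3-(methoxymethoxy)phenyl]ethenolate | COCO/C=C(\O[Li])c1ccc(OC)c(OCOC)c1 | intermediate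
18 | 3-[2,6-difluoro-4-methoxy-3,5-bis(3-methylbut-2-enyl)phenyl]-3-hydroxy-2-(methoxymethoxy)-1-[4-methoxy-3-(methoxymethoxy)phenyl]propan-1-one (racemic, both diastereomers) | COCOC(C(=O)c1ccc(OC)c(OCOC)c1)C(O)c1c(F)c(CC=C(C)C)c(OC)c(CC=C(C)C)c1F | intermediate
19 | 1-[2,6-difluoro-4-methoxy-3,5-bis(3-methylbut-2-enyl)phenyl]-2-(methoxymethoxy)-3-[4-methoxy-3-(methoxymethoxy)phenyl]propane-1,3-dione (racemic, enolisable) | COCOC(C(=O)c1ccc(OC)c(OCOC)c1)C(=O)c1c(F)c(CC=C(C)C)c(OC)c(CC=C(C)C)c1F | intermediate
20 | cesium enolate of 19 | COCOC(=C([O-])c1ccc(OC)c(OCOC)c1)C(=O)c1c(F)c(CC=C(C)C)c(OC)c(CC=C(C)C)c1F.[Cs+] | intermediate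
21 | 5-fluoro-7-methoxy-3-(methoxymethoxy)-2-[4-methoxy-3-(methoxymethoxy)phenyl]-6,8-bis(3-methylbut-2-enyl)chromen-4-one | COCOc1cc(-c2oc3c(CC=C(C)C)c(OC)c(CC=C(C)C)c(F)c3c(=O)c2OCOC)ccc1OC | intermediate
22 | 7-methoxy-3-(methoxymethoxy)-2-[4-methoxy-3-(methoxymethoxy)phenyl]-6,8-bis(3-methylbut-2-enyl)-5-[2-(methylsulfonyl)ethoxy]chromen-4-one | COCOc1cc(-c2oc3c(CC=C(C)C)c(OC)c(CC=C(C)C)c(OCCS(C)(=O)=O)c3c(=O)c2OCOC)ccc1OC | intermediate
23 | 5-hydroxy-7-methoxy-3-(methoxymethoxy)-2-[4-methoxy-3-(methoxymethoxy)phenyl]-6,8-bis(3-methylbut-2-enyl)chromen-4-one | COCOc1cc(-c2oc3c(CC=C(C)C)c(OC)c(CC=C(C)C)c(O)c3c(=O)c2OCOC)ccc1OC | intermediate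
24 | 3,5-dihydroxy-2-(3-hydroxy-4-methoxyphenyl)-7-methoxy-6,8-bis(3-methylbut-2-enyl)chromen-4-one | COc1ccc(-c2oc3c(CC=C(C)C)c(OC)c(CC=C(C)C)c(O)c3c(=O)c2O)cc1O | target

**Step count**

Total: 13 steps. Longest linear sequence: 10 steps (steps 1–5, then 9–13); the ring B branch (steps 6–8) joins at step 9.

**Steps most likely to fail**

Step 11 (ring C closure). The fluoride displacement may be slow because the 2,6-disubstituted aroyl group is twisted out of conjugation and shares the enolate charge; retro-Claisen cleavage of the diketone could then compete.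
Fallback: close ring C from a phenol by cyclodehydration instead. It sets out from 11. One fluoride of 11 is displaced with NaH and 2-(trimethylsilyl)ethanol (1.0 equiv, THF, 0 °C) to give 2-fluoro-4-methoxy-3,5-bis(3-methylbut-2-enyl)-6-[2-(trimethylsilyl)ethoxy]benzaldehyde F1. Aldol addition of enolate 17 as in step 9 gives the β-hydroxy ketone F2, and IBX oxidation as in step 10 gives the diketone F3. Bu4NF in THF at 50 °C cleaves the silylethyl ether to the o-hydroxyaryl diketone F4. This should close to its cyclic hemiketal and, on warming in AcOH at 60 °C, dehydrate to the flavone. The fallback returns to the route at 21.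

Step 12 (C5 fluoride to hydroxyl). The alkoxide may add at C2 and open the pyranone ring, or substitution may stall because the pyranone carbonyl activates C5 only weakly and the C6 prenyl group shields it.
Fallback: introduce the C5 oxygen on the much more electrophilic aldehyde, before ring C exists. It sets out from 11. Sodium allyloxide (allyl alcohol, NaH, 1.0 equiv, THF, 0 °C) replaces one fluoride to give 2-(allyloxy)-6-fluoro-4-methoxy-3,5-bis(3-methylbut-2-enyl)benzaldehyde F5. Aldol addition of 17 gives F6 and IBX oxidation gives the diketone F7. Cs2CO3 in DMF then closes ring C by displacement of the remaining fluoride, as in step 11, to give the 5-allyloxy flavone F8. Pd(PPh3)4 (zerovalent palladium) and morpholine in THF at rt remove the allyl group. The fallback returns to the route at 23.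

Step 3 (second prenylation). Lateral deprotonation of the benzylic/allylic CH2 of the first prenyl group may compete with ring lithiation, or the aryllithium may lose LiF to an aryne.
Fallback: generate the second aryllithium by bromine–lithium exchange instead of deprotonation. It sets out from 3. Aryllithium 5 (s-BuLi, THF, −78 °C) is quenched with BrCl2CCCl2Br to give (3-bromo-2,6-difluoro-4-methoxyphenyl)triethylsilane F9. Lithium 2,2,6,6-tetramethylpiperidide at −78 °C removes the remaining ring proton without touching the bromide, and CuBr·SMe2-catalysed reaction with 4 gives [3-bromo-2,6-difluoro-4-methoxy-5-(3-methylbut-2-enyl)phenyl]triethylsilane F10. t-BuLi (2 equiv, −78 °C) then exchanges the bromide far faster than any deprotonation, giving aryllithium 7, which is prenylated with 4 as in step 3. The fallback returns to the route at 8.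

**Further compounds**

F1 | step 11 | 2-fluoro-4-methoxy-3,5-bis(3-methylbut-2-enyl)-6-[2-(trimethylsilyl)ethoxy]benzaldehyde | COc1c(CC=C(C)C)c(F)c(C=O)c(OCC[Si](C)(C)C)c1CC=C(C)C
F2 | step 11 | 3-{2-fluoro-4-methoxy-3,5-bis(3-methylbut-2-enyl)-6-[2-(trimethylsilyl)ethoxy]phenyl}-3-hydroxy-2-(methoxymethoxy)-1-[4-methoxy-3-(methoxymethoxy)phenyl]propan-1-one | COCOC(C(=O)c1ccc(OC)c(OCOC)c1)C(O)c1c(F)c(CC=C(C)C)c(OC)c(CC=C(C)C)c1OCC[Si](C)(C)C
F3 | step 11 | 1-{2-fluoro-4-methoxy-3,5-bis(3-methylbut-2-enyl)-6-[2-(trimethylsilyl)ethoxy]phenyl}-2-(methoxymethoxy)-3-[4-methoxy-3-(methoxymethoxy)phenyl]propane-1,3-dione | COCOC(C(=O)c1ccc(OC)c(OCOC)c1)C(=O)c1c(F)c(CC=C(C)C)c(OC)c(CC=C(C)C)c1OCC[Si](C)(C)C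
F4 | step 11 | 1-[2-fluoro-6-hydroxy-4-methoxy-3,5-bis(3-methylbut-2-enyl)phenyl]-2-(methoxymethoxy)-3-[4-methoxy-3-(methoxymethoxy)phenyl]propane-1,3-dione | COCOC(C(=O)c1ccc(OC)c(OCOC)c1)C(=O)c1c(F)c(CC=C(C)C)c(OC)c(CC=C(C)C)c1O
F5 | step 12 | 2-(allyloxy)-6-fluoro-4-methoxy-3,5-bis(3-methylbut-2-enyl)benzaldehyde | C=CCOc1c(CC=C(C)C)c(OC)c(CC=C(C)C)c(F)c1C=O
F6 | step 12 | 3-[2-(allyloxy)-6-fluoro-4-methoxy-3,5-bis(3-methylbut-2-enyl)phenyl]-3-hydroxy-2-(methoxymethoxy)-1-[4-methoxy-3-(methoxymethoxy)phenyl]propan-1-one | COCOC(C(=O)c1ccc(OC)c(OCOC)c1)C(O)c1c(F)c(CC=C(C)C)c(OC)c(CC=C(C)C)c1OCC=C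
F7 | step 12 | 1-[2-(allyloxy)-6-fluoro-4-methoxy-3,5-bis(3-methylbut-2-enyl)phenyl]-2-(methoxymethoxy)-3-[4-methoxy-3-(methoxymethoxy)phenyl]propane-1,3-dione | COCOC(C(=O)c1ccc(OC)c(OCOC)c1)C(=O)c1c(F)c(CC=C(C)C)c(OC)c(CC=C(C)C)c1OCC=C
F8 | step 12 | 5-(allyloxy)-7-methoxy-3-(methoxymethoxy)-2-[4-methoxy-3-(methoxymethoxy)phenyl]-6,8-bis(3-methylbut-2-enyl)chromen-4-one | COCOc1cc(-c2oc3c(CC=C(C)C)c(OC)c(CC=C(C)C)c(OCC=C)c3c(=O)c2OCOC)ccc1OC
F9 | step 3 | (3-bromo-2,6-difluoro-4-methoxyphenyl)triethylsilane | CC[Si](CC)(CC)c1c(F)cc(OC)c(Br)c1F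
F10 | step 3 | [3-bromo-2,6-difluoro-4-methoxy-5-(3-methylbut-2-enyl)phenyl]triethylsilane | CC[Si](CC)(CC)c1c(F)c(CC=C(C)C)c(OC)c(Br)c1F
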